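**Plan**

- Numbering: tetralin C1 (aryl-bearing), C2, C3, C4 (CH2), C4a, C5–C8, C8a; C9 is the carbon on C2, C10 the carbon on C3. The target is the (1S,2R,3S) isomer: aryl trans to C9, C9/C10 cis.
- Enabling feature: ring B (C1–C2–C3–C4–C4a–C8a), fused to arene ring A and carrying the cis carbons C9/C10 on C2/C3, is the [4+2] adduct of an o-quinodimethane C1=C8a–C4a=C4 and a cis two-carbon dienophile.
- Retrosynthesis: C1–H goes back to C1–OH and the C9/C10 diol to a cis γ-lactone. C1–C2 and C3–C4 are then cut together (ortho-methyl diaryl ketone plus 2(5H)-furanone), and last the aryl–carbonyl bond C1–C8a (aryllithium plus 3,4,5-trimethoxybenzaldehyde).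
- Forward: ring A is dressed (acetonide, CHO to CH3), the diaryl ketone is assembled by ortho-lithiation, addition and oxidation, and ring B closes in one photochemical step. Lactone reduction, C1 deoxygenation and acetonide removal follow.
- Stereochemistry: C2/C3 cis comes from the Z-alkene of the furanone and their absolute sense from a chiral titanium TADDOLate. C1 comes from a silicon-tethered hydride delivered on the face that carries C9/C10.

Key step: step 5

Assumption: the route is written for the TADDOL antipode whose titanium complex exposes the furanone face that leads to the (2S,3S)-lactone.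

**Route**

Step 1
Reactants: 1 3,4-dihydroxy-5-methoxybenzaldehyde
Product: 2 7-methoxy-2,2-dimethyl-1,3-benzodioxole-5-carbaldehyde
Conditions: Me2C(OMe)2, TsOH·H2O (cat.), PhMe, reflux, 4 Å MS (Soxhlet)
Reagents that add atoms: 2,2-dimethoxypropane COC(C)(C)OC
Why: Acid-catalysed transketalisation of the catechol (isopropylidene ketal formation) is driven by removal of methanol, and any dimethyl acetal of the aldehyde reverts on aqueous work-up.

Step 2
Reactants: 2 7-methoxy-2,2-dimethyl-1,3-benzodioxole-5-carbaldehyde
Product: 4 4-methoxy-2,2,6-trimethyl-1,3-benzodioxole, via hydrazone 3 (not isolated)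
Conditions: N2H4·H2O, KOH, diethylene glycol, 130 → 195 °C
Reagents that add atoms: none
Why: The Wolff–Kishner reduction (Huang-Minlon variant) should turn the electron-rich aryl aldehyde into the methyl group through its hydrazone under basic conditions that the ketal and the aryl methyl ether tolerate.

Step 3
Reactants: 4 4-methoxy-2,2,6-trimethyl-1,3-benzodioxole + 5 3,4,5-trimethoxybenzaldehyde
Product: 7 rac-(7-methoxy-2,2,5-trimethyl-1,3-benzodioxol-4-yl)(3,4,5-trimethoxyphenyl)methanol, via aryllithium 6 (not isolated)
Conditions: n-BuLi, TMEDA, Et2O, 0 °C → rt; then 5, THF, −78 °C → rt; H2O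
Reagents that add atoms: none
Why: In this directed ortho-metalation the ring-constrained dioxole oxygen acidifies its ortho C–H more than the methoxy group does, so lithiation should occur between the dioxole oxygen and the methyl group, and 1,2-addition to the aldehyde gives a racemic carbinol whose stereocentre is removed in step 4.

Step 4
Reactants: 7 rac-(7-methoxy-2,2,5-trimethyl-1,3-benzodioxol-4-yl)(3,4,5-trimethoxyphenyl)methanol
Product: 8 (7-methoxy-2,2,5-trimethyl-1,3-benzodioxol-4-yl)(3,4,5-trimethoxyphenyl)methanone
Conditions: Dess–Martin periodinane, CH2Cl2, 0 °C → rt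
Reagents that add atoms: none
Why: Dess–Martin oxidation of a secondary diaryl carbinol to the diaryl ketone is mild enough for the ketal and the electron-rich rings.

Step 5
Reactants: 8 (7-methoxy-2,2,5-trimethyl-1,3-benzodioxol-4-yl)(3,4,5-trimethoxyphenyl)methanone + 9 2(5H)-furanone
Product: 11 (1R,2S,3S)-1-hydroxy cis-lactone adduct (7,8-acetonide; 6-OMe; C9 = lactone C=O on C2; C10 = OCH2 on C3; OH cis to C9; aryl trans to the lactone), via photodienol 10 (not isolated)
Conditions: hν (365 nm), Ti(Oi-Pr)4 (1.2 equiv), TADDOL (1.3 equiv, antipode chosen for the 2S,3S configuration of 11), 9 (3 equiv), degassed PhMe, 0 °C; then aq. NaHCO3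
Reagents that add atoms: none
Why: n,π* excitation of 8, intersystem crossing and 1,5-hydrogen transfer from the ortho methyl give the hydroxy-o-quinodimethane 10 with OH outside and aryl inside; titanium holds it as a six-membered chelate between the dienol oxygen and the neighbouring dioxole oxygen on C8, and it adds suprafacially to the C=C of 9 in an asynchronous concerted [4+2] cycloaddition. The closest known reactions are the photoenolisation/Diels–Alder trapping of ortho-methylbenzophenones by electron-poor alkenes and its Ti(Oi-Pr)4/chiral-diol enantioselective version with ortho-tolualdehydes. Ring B (C1–C2–C3–C4–C4a–C8a) closes by intermolecular [4+2] cycloaddition, forming C1–C2 and C3–C4 while ring A regains aromaticity. C2 and C3 are cis because both bonds form on one face of the Z-alkene of the furanone; C1 carries OH cis to C9 and aryl trans through the endo arrangement, in which the lactone carbonyl lies under the diene and binds the same titanium as the dienol oxygen; the absolute configuration follows from the TADDOLate, which blocks one face of the bound furanone. Regiochemistry (C1 to the α-carbon, the nucleophilic C4 terminus to the β-carbon) is secured by the oxygen donor on C1 and by the titanium bridge; because C1 is set again in step 8, the selectivity the route really needs here is the choice of furanone face, while degassing suppresses oxygen trapping of 10 and the acetonide offers no nearby hydrogen for a competing abstraction.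

Step 6
Reactants: 11 (1R,2S,3S)-1-hydroxy cis-lactone adduct
Product: 12 (1R,2R,3S)-2,3-bis(hydroxymethyl)-7,8-isopropylidenedioxy-6-methoxy-1-(3,4,5-trimethoxyphenyl)-1,2,3,4-tetrahydronaphthalen-1-ol
Conditions: LiAlH4, THF, −20 → 0 °C (11 added to the hydride); then H2O
Reagents that add atoms: none
Why: LiAlH4 reduction of the γ-lactone to the 1,4-diol should outrun retro-aldol cleavage of the β-hydroxy lactone when the substrate is added to excess hydride in the cold, and no stereocentre is touched.

Step 7
Reactants: 12 (1R,2R,3S)-triol
Product: 13 (1R,2R,3S)-2,3-bis[(di-tert-butylsilyl)oxymethyl]-7,8-isopropylidenedioxy-6-methoxy-1-(3,4,5-trimethoxyphenyl)-1,2,3,4-tetrahydronaphthalen-1-ol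
Conditions: t-Bu2SiHCl (2.4 equiv), imidazole, DMF, rt
Reagents that add atoms: di-tert-butylchlorosilane CC(C)(C)[SiH](Cl)C(C)(C)C
Why: Imidazole-promoted silyl ether formation takes the two primary alcohols and leaves the hindered tertiary diaryl carbinol free, which places two Si–H donors on the face of C9/C10 and masks the hydroxyls that could otherwise trap the C1 cation.

Step 8
Reactants: 13 (1R,2R,3S)-bis(di-tert-butylsilyl) ether
Product: 15 [(1S,2R,3S)-7,8-isopropylidenedioxy-6-methoxy-1-(3,4,5-trimethoxyphenyl)-1,2,3,4-tetrahydronaphthalene-2,3-diyl]dimethanol, via trifluoroacetoxysilyl ether 14 (not isolated)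
Conditions: CF3CO2H, CH2Cl2, −40 → 0 °C; then HF·pyridine, THF/pyridine, 0 °C → rt
Reagents that add atoms: none
Why: Proposed new method: the acid ionises the tertiary diaryl carbinol to a doubly benzylic C1 cation, and a 1,5-hydride shift from the C9–O–Si–H group through a six-membered transition state (or a 1,6-shift from the C10–O–Si–H group, which sits on the same face) should place H where OH stood, so that C1–H ends cis to C9 and the aryl trans (retention; the descriptor changes from R to S only because the priorities change), the silylium centre being caught as its trifluoroacetate before HF·pyridine strips both silicon groups; the closest known reactions are the intramolecular ionic hydrogenation of styrenes by di-tert-butylsilyl ether tethers and the Et3SiH/CF3CO2H deoxygenation of diaryl carbinols.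

Step 9
Reactants: 15 (1S,2R,3S)-acetonide diol
Product: 16 (1S,2R,3S)-2,3-bis(hydroxymethyl)-6-methoxy-1-(3,4,5-trimethoxyphenyl)-1,2,3,4-tetrahydronaphthalene-7,8-diol (target)
Conditions: 3 M HCl (aq), THF, 60 °C, argon
Reagents that add atoms: none
Why: Acid hydrolysis of the catechol isopropylidene ketal releases acetone and the free catechol, argon keeping the electron-rich catechol from air oxidation, while the three stereocentres carry only C–C and C–H bonds and cannot epimerise.

**Compound list**

1 | 3,4-dihydroxy-5-methoxybenzaldehyde | COc1cc(C=O)cc(O)c1O | starting material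
2 | 7-methoxy-2,2-dimethyl-1,3-benzodioxole-5-carbaldehyde | COc1cc(C=O)cc2OC(C)(C)Oc12 | intermediate
3 | (E)-hydrazone of 2 | COc1cc(/C=N/N)cc2OC(C)(C)Oc12 | intermediate (not isolated)
4 | 4-methoxy-2,2,6-trimethyl-1,3-benzodioxole | COc1cc(C)cc2OC(C)(C)Oc12 | intermediate
5 | 3,4,5-trimethoxybenzaldehyde | COc1cc(C=O)cc(OC)c1OC | starting material
6 | (7-methoxy-2,2,5-trimethyl-1,3-benzodioxol-4-yl)lithium | COc1cc(C)c([Li])c2OC(C)(C)Oc12 | intermediate (not isolated)
7 | rac-(7-methoxy-2,2,5-trimethyl-1,3-benzodioxol-4-yl)(3,4,5-trimethoxyphenyl)methanol (racemic carbinol) | COc1cc(C)c(C(O)c2cc(OC)c(OC)c(OC)c2)c2OC(C)(C)Oc12 | intermediate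
8 | (7-methoxy-2,2,5-trimethyl-1,3-benzodioxol-4-yl)(3,4,5-trimethoxyphenyl)methanone | COc1cc(C)c(C(=O)c2cc(OC)c(OC)c(OC)c2)c2OC(C)(C)Oc12 | intermediate
9 | 2(5H)-furanone | O=C1OCC=C1 | starting material
10 | photodienol (hydroxy-o-quinodimethane; OH outside, cis to C8; aryl inside; the "E-type" photoenol, formally Z by CIP because C8 bears oxygen) | C=C1C=C(OC)C2=C(OC(C)(C)O2)/C1=C(\O)c1cc(OC)c(OC)c(OC)c1 | intermediate (not isolated)
11 | (1R,2S,3S)-1-hydroxy cis-lactone adduct (C9 lactone carbonyl on C2, C10 OCH2 on C3, OH cis to C9, aryl trans) | COc1cc2c(c3OC(C)(C)Oc13)[C@](O)(c1cc(OC)c(OC)c(OC)c1)[C@@H](C(=O)OC3)[C@@H]3C2 | intermediate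
12 | (1R,2R,3S)-2,3-bis(hydroxymethyl)-7,8-isopropylidenedioxy-6-methoxy-1-(3,4,5-trimethoxyphenyl)-1,2,3,4-tetrahydronaphthalen-1-ol | COc1cc2c(c3OC(C)(C)Oc13)[C@](O)(c1cc(OC)c(OC)c(OC)c1)[C@@H](CO)[C@@H](CO)C2 | intermediate
13 | (1R,2R,3S)-bis(di-tert-butylsilyl) ether of 12 at O9 and O10 | COc1cc2c(c3OC(C)(C)Oc13)[C@](O)(c1cc(OC)c(OC)c(OC)c1)[C@@H](CO[SiH](C(C)(C)C)C(C)(C)C)[C@@H](CO[SiH](C(C)(C)C)C(C)(C)C)C2 | intermediate
14 | (1S,2R,3S)-C1-H tetralin with O9-Si(t-Bu)2(OCOCF3) and O10-SiH(t-Bu)2 | COc1cc2c(c3OC(C)(C)Oc13)[C@H](c1cc(OC)c(OC)c(OC)c1)[C@@H](CO[Si](OC(=O)C(F)(F)F)(C(C)(C)C)C(C)(C)C)[C@@H](CO[SiH](C(C)(C)C)C(C)(C)C)C2 | intermediate (not isolated)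
15 | [(1S,2R,3S)-7,8-isopropylidenedioxy-6-methoxy-1-(3,4,5-trimethoxyphenyl)-1,2,3,4-tetrahydronaphthalene-2,3-diyl]dimethanol | COc1cc2c(c3OC(C)(C)Oc13)[C@H](c1cc(OC)c(OC)c(OC)c1)[C@@H](CO)[C@@H](CO)C2 | intermediate
16 | (1S,2R,3S)-2,3-bis(hydroxymethyl)-6-methoxy-1-(3,4,5-trimethoxyphenyl)-1,2,3,4-tetrahydronaphthalene-7,8-diol | COc1cc2c(c(O)c1O)[C@H](c1cc(OC)c(OC)c(OC)c1)[C@@H](CO)[C@@H](CO)C2 | target

**Step count and risks**

Total steps: 9. Longest linear sequence: 9 steps (from 1; compounds 5 and 9 enter directly).

Steps most likely to fail, riskiest first: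

1. Step 8. The C1 cation may lose the C2 proton to give the 1-aryl-3,4-dihydronaphthalene, which erases C2. Protodesilylation may also free a silane that reduces the cation from the open face, opposite to C9/C10, and gives the 1,2-cis epimer. The fallback sets out from triol 12 and leaves out the silyl tether altogether. Hydrogenolysis of the tertiary benzylic C–OH over W-2 Raney nickel in refluxing ethanol is known to proceed with retention on nickel, and the two cis hydroxymethyl groups should anchor the same face on the metal. This should give the acetonide diol directly, so the route is rejoined at 15 and steps 7 and 8 are skipped; no new compound arises (entry F0).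

2. Step 5. The titanium complex may discriminate poorly between the two furanone faces. Trapping of the dienol by the only moderately reactive furanone may also be slow, so that the dienol reverts to the ketone or closes to a benzocyclobutenol. The fallback sets out from ketone 8 and replaces reagent control by auxiliary control. Irradiation (365 nm, degassed PhMe, no titanium) with (5S)-5-[(1S,2R,5S)-menthyloxy]-2(5H)-furanone, a more reactive dienophile that dienes attack anti to the menthyloxy group, should give the menthyloxy lactone adduct F1 with the same C2/C3 configuration. LiAlH4 in THF then reduces the lactone carbonyl and, after ring opening, the acetal carbon, releasing menthol and giving the triol, so the route is rejoined at 12.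

3. Step 3. Deprotonation may also take place next to the methoxy group, which would lead to the regioisomeric ketone. The fallback sets out from 4 and fixes the position by electrophilic substitution instead of kinetic deprotonation. NBS in MeCN at 0 °C should brominate para to the methoxy group at the position flanked by the tied-back dioxole oxygen, giving 4-bromo-7-methoxy-2,2,5-trimethyl-1,3-benzodioxole F2, whose substitution pattern can be secured before use. Bromine–lithium exchange (n-BuLi, THF, −78 °C) then gives the aryllithium, so the route is rejoined at 6, which is treated with 5 as in step 3.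

**Further compounds**

F0 | step 8 | none | none
F1 | step 5 | menthyloxy lactone adduct ((10S)-10-[(1S,2R,5S)-menthyloxy] analogue of 11) | COc1cc2c(c3OC(C)(C)Oc13)[C@](O)(c1cc(OC)c(OC)c(OC)c1)[C@@H](C(=O)O[C@@H]3O[C@H]1C[C@@H](C)CC[C@@H]1C(C)C)[C@@H]3C2
F2 | step 3 | 4-bromo-7-methoxy-2,2,5-trimethyl-1,3-benzodioxole | COc1cc(C)c(Br)c2OC(C)(C)Oc12
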